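**Retrosynthetic overview**
1. Target 15 ⇐ 14 by removal of the 4'-O-pivalate, which both differentiates the two hydroxyls of ring B and deactivates that ring.
2. 14 ⇐ 2 + 11 in one pot: C4–C4a bond and the C3 stereocentre by acid-catalysed enantioselective Friedel–Crafts opening of a prochiral 3-aryloxetane, then O1–C2 closure (ring C) and aryl propargyl ether Claisen/oxa-6π cascade (ring D).
3. 11 ⇐ 4-bromoresorcinol: pivalate on the OH para to Br, Negishi coupling with 3-iodooxetane, O-propargylation of the remaining OH.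
4. 2 ⇐ 2,4,6-trihydroxybenzaldehyde by 4-O-methylation; the symmetry of 2 makes the ring-A substitution pattern unambiguous.
5. Ring order: rings A and B come from the starting materials; ring C and then ring D are formed last, in the same operation.

Assumption: the sense of induction of the chiral phosphoric acid in step 5 cannot be predicted with certainty; the catalyst is defined as the enantiomer that gives the (R)-alcohol in a test run.

**Step 1**
Reactants: 1 2,4,6-trihydroxybenzaldehyde
Product: 2 2,6-dihydroxy-4-methoxybenzaldehyde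
Conditions: Me2SO4 (1.0 equiv), K2CO3 (1.0 equiv), acetone, 0 → 25 °C
Reagents that add atoms: dimethyl sulfate, COS(=O)(=O)OC
Why: Williamson O-methylation with one equivalent of a hard electrophile goes to the 4-OH, the only hydroxyl not hydrogen-bonded to the formyl group and the most acidic one, giving a symmetric phenol whose two free ring carbons and two OH groups are equivalent.

**Step 2**
Reactants: 3 4-bromobenzene-1,3-diol (4-bromoresorcinol)
Product: 4 4-bromo-3-hydroxyphenyl pivalate
Conditions: PivCl (1.0 equiv), Et3N (1.05 equiv), CH2Cl2, −40 → 0 °C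
Reagents that add atoms: pivaloyl chloride, CC(C)(C)C(Cl)=O
Why: Kinetically controlled mono-acylation, in which the bulky acyl chloride takes the OH para to Br because it is unhindered and its phenoxide is the more nucleophilic one, while the ortho-bromo OH stays free.

**Step 3**
Reactants: 4 4-bromo-3-hydroxyphenyl pivalate; 5 3-iodooxetane
Product: 9 3-hydroxy-4-(oxetan-3-yl)phenyl pivalate, via silylated bromide 6 (not isolated), via oxetan-3-ylzinc iodide 7 (not isolated), via silylated aryl oxetane 8 (not isolated)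
Conditions: HMDS (0.6 equiv), cat. (NH4)2SO4, THF, 60 °C, evaporate; 5, Zn dust, LiCl, THF, 35 °C; then Pd(OAc)2 (3 mol%), CPhos (6 mol%), THF, 25 → 45 °C; then MeOH, K2CO3 (0.1 equiv), 0 °C, pH 8 work-up
Reagents that add atoms: none
Why: Negishi coupling of the secondary alkylzinc (zinc insertion into the C–I bond) with the aryl bromide at a zerovalent palladium/CPhos catalyst, with the phenol silylated in the flask so that it neither quenches the zinc reagent nor opens the oxetane under zinc halide Lewis acidity; basic methanolysis then frees the phenol.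

**Step 4**
Reactants: 9 3-hydroxy-4-(oxetan-3-yl)phenyl pivalate; 10 3-chloro-3-methylbut-1-yne
Product: 11 3-[(2-methylbut-3-yn-2-yl)oxy]-4-(oxetan-3-yl)phenyl pivalate
Conditions: 10 (1.5 equiv), DBU (1.5 equiv), CuCl2·2H2O (1 mol%), MeCN, 0 → 25 °C
Reagents that add atoms: none
Why: Copper-catalysed propargylic etherification of the phenoxide with the tertiary propargylic chloride (via a copper acetylide), run cold and basic so that the oxetane and the pivalate survive; it places the three-carbon unit of ring D on the oxygen ortho to the oxetane.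

**Step 5**
Reactants: 2 2,6-dihydroxy-4-methoxybenzaldehyde; 11 3-[(2-methylbut-3-yn-2-yl)oxy]-4-(oxetan-3-yl)phenyl pivalate
Product: 14 8-[(3R)-8-formyl-7-hydroxy-5-methoxychroman-3-yl]-2,2-dimethyl-2H-chromen-5-yl pivalate, via ring-opened alcohol 12 (not isolated), via chroman propargyl ether 13 (not isolated)
Conditions: 2 (2 equiv), STRIP (spirobiindane phosphoric acid with 2,4,6-triisopropylphenyl groups, 10 mol%, the enantiomer that gives (R)-12), 4 Å MS, PhMe, 40 °C; then Et3N (0.2 equiv), PPh3 (1.3 equiv), DIAD (1.3 equiv), PhMe (0.01 M), 0 → 25 °C; then 150 °C, sealed tube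
Reagents that add atoms: none
Why: Proposed new method: the chiral phosphoric acid protonates the oxetane oxygen of 11 while its P=O oxygen hydrogen-bonds a phenolic OH of 2, so the only free, strongly activated ring carbon of the symmetric phenol opens one of the two enantiotopic CH2–O bonds in an SN2-type Friedel–Crafts alkylation and sets C3 as (R) in 12 (closest known chemistry: phosphoric acid- and squaramide-catalysed enantioselective desymmetrisation of 3-aryloxetanes by thiol, halide and tethered O/N nucleophiles, and acid-catalysed ortho-Friedel–Crafts alkylation of phenols); the released primary alcohol is then closed onto the neighbouring chelated OH by a Mitsunobu reaction (ring C, the stereocentre is not the reacting carbon), and heating triggers the aryl propargyl ether Claisen rearrangement to the only free ortho carbon, [1,5]-H shift and oxa-6π electrocyclisation (ring D).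

**Step 6**
Reactants: 14 8-[(3R)-8-formyl-7-hydroxy-5-methoxychroman-3-yl]-2,2-dimethyl-2H-chromen-5-yl pivalate
Product: 15 (3R)-7-hydroxy-3-(5-hydroxy-2,2-dimethyl-2H-chromen-8-yl)-5-methoxychromane-8-carbaldehyde
Conditions: K2CO3 (2 equiv), MeOH, 25 °C, N2; aq. NH4Cl
Reagents that add atoms: none
Why: Base-mediated transesterification of the aryl pivalate with methanol, which leaves the chelated aldehyde, the chromene double bond and the non-acidic C3 stereocentre untouched.

**Compound list**
1 | 2,4,6-trihydroxybenzaldehyde | O=Cc1c(O)cc(O)cc1O | starting material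
2 | 2,6-dihydroxy-4-methoxybenzaldehyde | COc1cc(O)c(C=O)c(O)c1 | intermediate
3 | 4-bromobenzene-1,3-diol (4-bromoresorcinol) | Oc1ccc(Br)c(O)c1 | starting material
4 | 4-bromo-3-hydroxyphenyl pivalate | CC(C)(C)C(=O)Oc1ccc(Br)c(O)c1 | intermediate
5 | 3-iodooxetane | IC1COC1 | starting material
6 | 4-bromo-3-(trimethylsilyloxy)phenyl pivalate | CC(C)(C)C(=O)Oc1ccc(Br)c(O[Si](C)(C)C)c1 | intermediate
7 | oxetan-3-ylzinc iodide | I[Zn]C1COC1 | intermediate
8 | 4-(oxetan-3-yl)-3-(trimethylsilyloxy)phenyl pivalate | CC(C)(C)C(=O)Oc1ccc(C2COC2)c(O[Si](C)(C)C)c1 | intermediate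
9 | 3-hydroxy-4-(oxetan-3-yl)phenyl pivalate | CC(C)(C)C(=O)Oc1ccc(C2COC2)c(O)c1 | intermediate
10 | 3-chloro-3-methylbut-1-yne | CC(C)(Cl)C#C | starting material
11 | 3-[(2-methylbut-3-yn-2-yl)oxy]-4-(oxetan-3-yl)phenyl pivalate | CC(C)(C)C(=O)Oc1ccc(C2COC2)c(OC(C)(C)C#C)c1 | intermediate
12 | 4-[(2R)-1-(3-formyl-2,4-dihydroxy-6-methoxyphenyl)-3-hydroxypropan-2-yl]-3-[(2-methylbut-3-yn-2-yl)oxy]phenyl pivalate | COc1cc(O)c(C=O)c(O)c1C[C@H](c1ccc(OC(=O)C(C)(C)C)cc1OC(C)(C)C#C)CO | intermediate
13 | 4-[(3R)-8-formyl-7-hydroxy-5-methoxychroman-3-yl]-3-[(2-methylbut-3-yn-2-yl)oxy]phenyl pivalate | COc1cc(O)c(C=O)c2c1C[C@H](c1ccc(OC(=O)C(C)(C)C)cc1OC(C)(C)C#C)CO2 | intermediate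
14 | 8-[(3R)-8-formyl-7-hydroxy-5-methoxychroman-3-yl]-2,2-dimethyl-2H-chromen-5-yl pivalate | COc1cc(O)c(C=O)c2c1C[C@H](c1ccc(OC(=O)C(C)(C)C)c3c1OC(C)(C)C=C3)CO2 | intermediate
15 | (3R)-7-hydroxy-3-(5-hydroxy-2,2-dimethyl-2H-chromen-8-yl)-5-methoxychromane-8-carbaldehyde | COc1cc(O)c(C=O)c2c1C[C@H](c1ccc(O)c3c1OC(C)(C)C=C3)CO2 | target

**Totals**
Total step count: 6. Longest linear sequence: 5 (steps 2 to 6, from 4-bromoresorcinol).

**Steps most likely to fail**

Step 5. A carbon nucleophile has not been used in this oxetane desymmetrisation. The deactivated phenol may react slowly, and O-alkylation, opening by the product alcohol or participation of the neighbouring aryl ether oxygen may compete. The ee is unknown. The fallback sets out from 11 and rejoins at 13. Oxetane 11 is opened with TMSBr under a chiral squaramide hydrogen-bond-donor catalyst (the known enantioselective bromide opening of 3-aryloxetanes, catalyst enantiomer chosen for the R product) to give 4-[(2R)-1-bromo-3-(trimethylsilyloxy)propan-2-yl]-3-[(2-methylbut-3-yn-2-yl)oxy]phenyl pivalate F1. Methanolysis of the silyl ether gives 4-[(2R)-1-bromo-3-hydroxypropan-2-yl]-3-[(2-methylbut-3-yn-2-yl)oxy]phenyl pivalate F2. A Mitsunobu reaction with excess 2 gives the mono-ether 4-[(2R)-1-bromo-3-(2-formyl-3-hydroxy-5-methoxyphenoxy)propan-2-yl]-3-[(2-methylbut-3-yn-2-yl)oxy]phenyl pivalate F3. Cs2CO3 in DMF at 60 °C then closes ring C by intramolecular C-alkylation of the phenoxide at the carbon para to O−, giving 13, which is heated on to 14 as in step 5. Elimination of HBr is the main hazard of this ring closure.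

Step 3. The secondary zinc reagent must couple at a hindered ortho-siloxy bromide. Early loss of the silyl group would let the phenol quench 7 or open the oxetane, and 9 rearranges to a dihydrobenzofuran under acid. The fallback sets out from 4 and rejoins at 9. Phenol 4 is silylated (TBSCl, imidazole) to 4-bromo-3-[(tert-butyldimethylsilyl)oxy]phenyl pivalate F4. F4 is joined to 5 by a nickel-catalysed reductive cross-electrophile coupling (NiBr2(dme), 4,4'-di-tert-butyl-2,2'-bipyridine, Mn powder, NaI, DMA, 60 °C; no organozinc and no zinc halide) to give 3-[(tert-butyldimethylsilyl)oxy]-4-(oxetan-3-yl)phenyl pivalate F5. Buffered fluoride (TBAF/AcOH, THF, 0 °C) then gives 9.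

Step 1. Mono-O-methylation may be accompanied by di-O-methylation and C-methylation. The fallback sets out from 1 and rejoins at 2. Aldehyde 1 is exhaustively O-methylated (excess Me2SO4, K2CO3, acetone, reflux) to 2,4,6-trimethoxybenzaldehyde F6. AlCl3 in CH2Cl2 then cleaves only the two methoxy groups ortho to the formyl group (chelation-controlled demethylation) and returns 2.

**Further compounds**
F1 | step 5 | 4-[(2R)-1-bromo-3-(trimethylsilyloxy)propan-2-yl]-3-[(2-methylbut-3-yn-2-yl)oxy]phenyl pivalate | BrC[C@H](c1ccc(OC(=O)C(C)(C)C)cc1OC(C)(C)C#C)CO[Si](C)(C)C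
F2 | step 5 | 4-[(2R)-1-bromo-3-hydroxypropan-2-yl]-3-[(2-methylbut-3-yn-2-yl)oxy]phenyl pivalate | BrC[C@H](c1ccc(OC(=O)C(C)(C)C)cc1OC(C)(C)C#C)CO
F3 | step 5 | 4-[(2R)-1-bromo-3-(2-formyl-3-hydroxy-5-methoxyphenoxy)propan-2-yl]-3-[(2-methylbut-3-yn-2-yl)oxy]phenyl pivalate | COc1cc(O)c(C=O)c(OC[C@@H](c2ccc(OC(=O)C(C)(C)C)cc2OC(C)(C)C#C)CBr)c1
F4 | step 3 | 4-bromo-3-[(tert-butyldimethylsilyl)oxy]phenyl pivalate | CC(C)(C)C(=O)Oc1ccc(Br)c(O[Si](C)(C)C(C)(C)C)c1
F5 | step 3 | 3-[(tert-butyldimethylsilyl)oxy]-4-(oxetan-3-yl)phenyl pivalate | CC(C)(C)C(=O)Oc1ccc(C2COC2)c(O[Si](C)(C)C(C)(C)C)c1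
F6 | step 1 | 2,4,6-trimethoxybenzaldehyde | COc1cc(OC)c(C=O)c(OC)c1
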